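**Retrosynthetic overview**
1. C8 carbinol: reagent-controlled CBS reduction of the cross-conjugated dienone, which comes from the C7 ketone by Tebbe methylenation and SeO2/MnO2 oxidation of the only allylic CH2.
2. C3–Cl / C2–Br: retentive chlorodehydroxylation of a trans-bromohydrin, made by axial methyl addition to an α-bromo ketone whose bromine sits equatorial, cis to C11.
3. Spiro centre C6 and ring B: catalytic enantioselective Diels–Alder union of an exo-methylene enone (ring A fragment) with 3-bromo-2-silyloxybutadiene.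
4. Ring A fragment from cyclohexane-1,3-dione (gem-dimethylation, enol triflate to alkenyl bromide, Wittig, allylic oxidation); diene from methyl vinyl ketone (Br2, Et3N, TIPSOTf).
5. Ring order: ring A first (the dione carbocycle), ring B second (Diels–Alder).

Assumption: names use spiro[5.5]undecane (chamigrene) numbering (C1–C5 halogenated ring, C6 spiro, C7–C11 ring A), and the sense of induction of the chiral catalysts in steps 9 and 14 is taken from the usual models; if a first run gives the antipode, the mirror-image catalyst is used.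

**Ring A fragment**

Step 1
Reactants: 1 cyclohexane-1,3-dione
Product: 3 2,2-dimethylcyclohexane-1,3-dione, via 2-methylcyclohexane-1,3-dione 2 (not isolated)
Conditions: MeI (3 equiv), K2CO3 (3 equiv), acetone, reflux
Reagents that add atoms: iodomethane, CI
Why: Twofold C-alkylation of the 1,3-diketone enolate (enolate alkylation) installs the gem-dimethyl carbon C11 between the two carbonyls; no stereocentre is formed.

Step 2
Reactants: 3 2,2-dimethylcyclohexane-1,3-dione
Product: 4 6,6-dimethyl-5-oxocyclohex-1-en-1-yl trifluoromethanesulfonate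
Conditions: KHMDS (1.05 equiv), THF, −78 °C; PhNTf2, −78 to 0 °C
Reagents that add atoms: N-phenylbis(trifluoromethanesulfonimide), O=S(=O)(N(c1ccccc1)S(=O)(=O)C(F)(F)F)C(F)(F)F
Why: Kinetic deprotonation of one of the two equivalent ketones and O-sulfonylation (enol triflate formation) can only place the double bond away from the quaternary carbon, which fixes the later C9=C10 position.

Step 3
Reactants: 4 6,6-dimethyl-5-oxocyclohex-1-en-1-yl trifluoromethanesulfonate
Product: 5 3-bromo-2,2-dimethylcyclohex-3-en-1-one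
Conditions: Ni(cod)2 (10 mol%), LiBr (3 equiv), DMA/THF, 23 °C
Reagents that add atoms: lithium bromide, [Li+].[Br-]
Why: Nickel(0)-catalysed triflate–halide exchange (oxidative addition, halide metathesis, reductive elimination) turns the alkenyl triflate into the alkenyl bromide at the same carbon and tolerates the ketone.

Step 4
Reactants: 5 3-bromo-2,2-dimethylcyclohex-3-en-1-one
Product: 6 1-bromo-6,6-dimethyl-5-methylidenecyclohex-1-ene
Conditions: Ph3PCH3Br (2 equiv), KOtBu (2 equiv), toluene, 90 °C
Reagents that add atoms: methyltriphenylphosphonium bromide, C[P+](c1ccccc1)(c1ccccc1)c1ccccc1.[Br-]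
Why: Wittig methylenation of the remaining hindered ketone under forcing conditions gives the exocyclic alkene; the alkenyl bromide does not react with the ylide.

Step 5
Reactants: 6 1-bromo-6,6-dimethyl-5-methylidenecyclohex-1-ene
Product: 8 4-bromo-5,5-dimethyl-6-methylidenecyclohex-3-en-1-one, via racemic allylic alcohol 7 (not isolated)
Conditions: SeO2 (0.5 equiv), t-BuOOH (3 equiv), CH2Cl2, 0 to 23 °C; filter; MnO2 (15 equiv), CH2Cl2, 23 °C; use at once
Reagents that add atoms: tert-butyl hydroperoxide, CC(C)(C)OO; selenium dioxide, O=[Se]=O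
Why: SeO2 allylic oxidation (ene reaction then [2,3]-sigmatropic shift) attacks the more electron-rich 1,1-disubstituted alkene at its only allylic CH2 while keeping the exocyclic double bond, and MnO2 oxidises the allylic alcohol to the α-methylene ketone.

**Diene fragment**

Step 6
Reactants: 9 but-3-en-2-one (methyl vinyl ketone)
Product: 10 rac-3,4-dibromobutan-2-one
Conditions: Br2 (1.0 equiv), CH2Cl2, −15 °C
Reagents that add atoms: bromine, BrBr
Why: Electrophilic anti addition of bromine to the enone double bond (alkene bromination) gives the vicinal dibromide as a racemate whose stereocentre is removed in the next step.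

Step 7
Reactants: 10 rac-3,4-dibromobutan-2-one
Product: 11 3-bromobut-3-en-2-one
Conditions: Et3N (1.1 equiv), Et2O, 0 °C
Reagents that add atoms: none
Why: E1cB dehydrobromination (loss of the acidic α-hydrogen and the β-bromide) gives the α-bromo enone.

Step 8
Reactants: 11 3-bromobut-3-en-2-one
Product: 12 [(3-bromobuta-1,3-dien-2-yl)oxy]tri(propan-2-yl)silane
Conditions: TIPSOTf (1.1 equiv), Et3N (1.5 equiv), CH2Cl2, −78 to 0 °C
Reagents that add atoms: tri(propan-2-yl)silyl trifluoromethanesulfonate, CC(C)[Si](OS(=O)(=O)C(F)(F)F)(C(C)C)C(C)C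
Why: Soft enolisation of the methyl ketone with silyl triflate and amine (silyl enol ether formation) gives the 2-silyloxy diene; only the methyl group can enolise.

**Fragment union and endgame**

Step 9
Reactants: 8 4-bromo-5,5-dimethyl-6-methylidenecyclohex-3-en-1-one; 12 [(3-bromobuta-1,3-dien-2-yl)oxy]tri(propan-2-yl)silane (2 equiv)
Product: 14 (2S,6R)-2,10-dibromo-11,11-dimethylspiro[5.5]undec-9-ene-3,7-dione, via silyl enol ether cycloadduct 13 (not isolated)
Conditions: (S)-o-tolyl-oxazaborolidinium triflimide (20 mol%), CH2Cl2, −78 to −40 °C; then HF·pyridine, THF, 0 °C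
Reagents that add atoms: none
Why: In this chiral Lewis acid catalysed Diels–Alder reaction the diene CH2 next to C–OSi bonds to the exocyclic CH2 of the s-cis enone (para regiochemistry, O at C3 and Br at C2), the catalyst blocks one enone face and sets the spiro centre C6 (R), and protodesilylation protonates C2 axially so that bromine ends up equatorial and cis to C11 (2S), which is also the thermodynamic epimer because an axial bromine would clash with the axial C7.

Step 10
Reactants: 14 (2S,6R)-2,10-dibromo-11,11-dimethylspiro[5.5]undec-9-ene-3,7-dione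
Product: 15 (2S,3S,6R)-2,10-dibromo-3-hydroxy-3,11,11-trimethylspiro[5.5]undec-9-en-7-one
Conditions: MAD (2 equiv), toluene, −78 °C; MeLi (1.3 equiv), −78 °C; aq. NH4Cl at −78 °C
Reagents that add atoms: methyllithium, [Li]C
Why: In this amphiphilic carbonyl alkylation the bulky aluminium phenoxide MAD complexes the unhindered C3 ketone on its equatorial side so that methyllithium adds axially (1,2-addition), giving the equatorial tertiary alcohol trans to the C2 bromine (3S), while the C7 ketone is shielded by the neighbouring quaternary carbons.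

Step 11
Reactants: 15 (2S,3S,6R)-2,10-dibromo-3-hydroxy-3,11,11-trimethylspiro[5.5]undec-9-en-7-one
Product: 17 (2S,3S,6R)-2,10-dibromo-3-chloro-3,11,11-trimethylspiro[5.5]undec-9-en-7-one, via chlorosulfite 16 (not isolated)
Conditions: SOCl2 (3 equiv), TiCl4 (10 mol%), CH2Cl2, −20 to 0 °C
Reagents that add atoms: thionyl chloride, O=S(Cl)Cl
Why: Chlorodehydroxylation through the chlorosulfite with internal return (SNi type, front-side chloride delivery promoted by TiCl4 and anti to the neighbouring bromine, which can bridge the developing cation) replaces OH by Cl with retention at C3 (3S), so Br and Cl end up trans.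

Step 12
Reactants: 17 (2S,3S,6R)-2,10-dibromo-3-chloro-3,11,11-trimethylspiro[5.5]undec-9-en-7-one
Product: 18 (2S,3S,6S)-2,10-dibromo-3-chloro-3,11,11-trimethyl-7-methylidenespiro[5.5]undec-9-ene
Conditions: Tebbe reagent (2 equiv), pyridine, THF/toluene, −40 to 23 °C
Reagents that add atoms: Tebbe reagent, C[Al-]1(C)C[Ti]([Cl+]1)(C1C=CC=C1)C1C=CC=C1
Why: Tebbe olefination ([2+2] cycloaddition of the titanium methylidene to the carbonyl and cycloreversion) methylenates the hindered, enolisable C7 ketone under non-basic conditions that leave the alkyl halides untouched.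

Step 13
Reactants: 18 (2S,3S,6S)-2,10-dibromo-3-chloro-3,11,11-trimethyl-7-methylidenespiro[5.5]undec-9-ene
Product: 20 (2S,3S,6S)-2,10-dibromo-3-chloro-3,11,11-trimethyl-7-methylidenespiro[5.5]undec-9-en-8-one, via C8-epimeric allylic alcohols 19 (not isolated)
Conditions: SeO2 (0.5 equiv), t-BuOOH (3 equiv), CH2Cl2, 23 °C; filter; MnO2 (15 equiv), CH2Cl2, 23 °C
Reagents that add atoms: tert-butyl hydroperoxide, CC(C)(C)OO; selenium dioxide, O=[Se]=O
Why: SeO2 allylic oxidation (ene reaction, [2,3]-sigmatropic shift) hydroxylates C8, the only allylic C–H position in the molecule, with the exocyclic alkene retained, and MnO2 oxidises the doubly allylic alcohols to the cross-conjugated dienone, so the C8 configuration of 19 does not matter.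

Step 14
Reactants: 20 (2S,3S,6S)-2,10-dibromo-3-chloro-3,11,11-trimethyl-7-methylidenespiro[5.5]undec-9-en-8-one
Product: 21 (2S,3S,6S,8R)-2,10-dibromo-3-chloro-3,11,11-trimethyl-7-methylidenespiro[5.5]undec-9-en-8-ol (target)
Conditions: (S)-Me-CBS (20 mol%), catecholborane (1.5 equiv), toluene, −78 °C
Reagents that add atoms: none
Why: In this Corey–Bakshi–Shibata reduction the ketone binds the oxazaborolidine–borane complex with its α-branched C7 alkenyl arm as the large group and hydride is delivered to one carbonyl face (1,2-reduction), giving the (8R) allylic alcohol under reagent control.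

**Compound list**
1 | cyclohexane-1,3-dione | O=C1CCCC(=O)C1 | starting material
2 | 2-methylcyclohexane-1,3-dione | CC1C(=O)CCCC1=O | intermediate
3 | 2,2-dimethylcyclohexane-1,3-dione | CC1(C)C(=O)CCCC1=O | intermediate
4 | 6,6-dimethyl-5-oxocyclohex-1-en-1-yl trifluoromethanesulfonate | CC1(C)C(=O)CCC=C1OS(=O)(=O)C(F)(F)F | intermediate
5 | 3-bromo-2,2-dimethylcyclohex-3-en-1-one | CC1(C)C(=O)CCC=C1Br | intermediate
6 | 1-bromo-6,6-dimethyl-5-methylidenecyclohex-1-ene | C=C1CCC=C(Br)C1(C)C | intermediate
7 | rac-4-bromo-5,5-dimethyl-6-methylidenecyclohex-3-en-1-ol | C=C1C(O)CC=C(Br)C1(C)C | intermediate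
8 | 4-bromo-5,5-dimethyl-6-methylidenecyclohex-3-en-1-one | C=C1C(=O)CC=C(Br)C1(C)C | intermediate
9 | but-3-en-2-one (methyl vinyl ketone) | CC(=O)C=C | starting material
10 | rac-3,4-dibromobutan-2-one | CC(=O)C(Br)CBr | intermediate
11 | 3-bromobut-3-en-2-one | CC(=O)C(Br)=C | intermediate
12 | [(3-bromobuta-1,3-dien-2-yl)oxy]tri(propan-2-yl)silane | C=C(Br)C(=C)O[Si](C(C)C)(C(C)C)C(C)C | intermediate
13 | (6R)-2,10-dibromo-11,11-dimethyl-3-{[tri(propan-2-yl)silyl]oxy}spiro[5.5]undeca-2,9-dien-7-one | O=C1CC=C(Br)C(C)(C)[C@]12CCC(O[Si](C(C)C)(C(C)C)C(C)C)=C(Br)C2 | intermediate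
14 | (2S,6R)-2,10-dibromo-11,11-dimethylspiro[5.5]undec-9-ene-3,7-dione (Br equatorial, cis to C11) | O=C1CC=C(Br)C(C)(C)[C@]12CCC(=O)[C@@H](Br)C2 | intermediate
15 | (2S,3S,6R)-2,10-dibromo-3-hydroxy-3,11,11-trimethylspiro[5.5]undec-9-en-7-one (OH trans to Br) | O=C1CC=C(Br)C(C)(C)[C@]12CC[C@](C)(O)[C@@H](Br)C2 | intermediate
16 | chlorosulfite of 15, (2S,3S,6R)-2,10-dibromo-3,11,11-trimethyl-7-oxospiro[5.5]undec-9-en-3-yl sulfurochloridite | O=C1CC=C(Br)C(C)(C)[C@]12CC[C@](C)(OS(Cl)=O)[C@@H](Br)C2 | intermediate
17 | (2S,3S,6R)-2,10-dibromo-3-chloro-3,11,11-trimethylspiro[5.5]undec-9-en-7-one | O=C1CC=C(Br)C(C)(C)[C@]12CC[C@](C)(Cl)[C@@H](Br)C2 | intermediate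
18 | (2S,3S,6S)-2,10-dibromo-3-chloro-3,11,11-trimethyl-7-methylidenespiro[5.5]undec-9-ene | C=C1CC=C(Br)C(C)(C)[C@]12CC[C@](C)(Cl)[C@@H](Br)C2 | intermediate
19 | (2S,3S,6S)-2,10-dibromo-3-chloro-3,11,11-trimethyl-7-methylidenespiro[5.5]undec-9-en-8-ol, both C8 epimers | C=C1C(O)C=C(Br)C(C)(C)[C@]12CC[C@](C)(Cl)[C@@H](Br)C2 | intermediate
20 | (2S,3S,6S)-2,10-dibromo-3-chloro-3,11,11-trimethyl-7-methylidenespiro[5.5]undec-9-en-8-one | C=C1C(=O)C=C(Br)C(C)(C)[C@]12CC[C@](C)(Cl)[C@@H](Br)C2 | intermediate
21 | (2S,3S,6S,8R)-2,10-dibromo-3-chloro-3,11,11-trimethyl-7-methylidenespiro[5.5]undec-9-en-8-ol | C=C1[C@H](O)C=C(Br)C(C)(C)[C@]12CC[C@](C)(Cl)[C@@H](Br)C2 | target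

**Step count**
Total step count: 14.
Longest linear sequence: 11 steps (steps 1–5 and 9–14, from cyclohexane-1,3-dione). The three-step diene arm (steps 6–8) joins at step 9.

**Three steps most likely to fail, with fallbacks**

Step 9 (asymmetric Diels–Alder with the brominated diene; risk: low reactivity or selectivity of this unusual diene). The fallback sets out from 8, with 9 as the diene source, and comes back at 14. Methyl vinyl ketone 9 is silylated directly (TIPSOTf, Et3N) to tri(propan-2-yl)(buta-1,3-dien-2-yloxy)silane F1, a standard diene for this catalyst. The same catalysed cycloaddition with 8 gives the isolable (6R)-10-bromo-11,11-dimethyl-3-{[tri(propan-2-yl)silyl]oxy}spiro[5.5]undeca-2,9-dien-7-one F2. Its regiodefined silyl enol ether is then brominated at C2 with NBS (THF, −78 °C), and LiBr in acetone equilibrates C2 to the equatorial bromide 14.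

Step 11 (tertiary alcohol to chloride with retention; risk: elimination or loss of C3 control). The fallback sets out from 14 and comes back at 17. Only the unhindered C3 ketone is methylenated (Tebbe reagent, 1.05 equiv, −78 to −40 °C) to (2S,6R)-2,10-dibromo-11,11-dimethyl-3-methylidenespiro[5.5]undec-9-en-7-one F3. Gaseous HCl (CH2Cl2, −78 °C) is then added in the Markovnikov sense; the tertiary cation is bridged by the C2 bromine, so chloride enters anti to Br and gives 17.

Step 14 (CBS reduction; risk: the two alkenyl arms are not differentiated well enough). The fallback sets out from 20 and comes back at 21. Luche reduction (NaBH4, CeCl3·7H2O, MeOH, −78 °C) gives 21 together with its C8 epimer (2S,3S,6S,8S)-2,10-dibromo-3-chloro-3,11,11-trimethyl-7-methylidenespiro[5.5]undec-9-en-8-ol F4. After chromatographic separation, F4 is inverted by Mitsunobu esterification (4-nitrobenzoic acid, PPh3, DIAD) to (2S,3S,6S,8R)-2,10-dibromo-3-chloro-3,11,11-trimethyl-7-methylidenespiro[5.5]undec-9-en-8-yl 4-nitrobenzoate F5. K2CO3 in MeOH cleaves F5 to 21.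

**Further compounds**
F1 | step 9 | tri(propan-2-yl)(buta-1,3-dien-2-yloxy)silane | C=CC(=C)O[Si](C(C)C)(C(C)C)C(C)C
F2 | step 9 | (6R)-10-bromo-11,11-dimethyl-3-{[tri(propan-2-yl)silyl]oxy}spiro[5.5]undeca-2,9-dien-7-one | O=C1CC=C(Br)C(C)(C)[C@]12CCC(O[Si](C(C)C)(C(C)C)C(C)C)=CC2
F3 | step 11 | (2S,6R)-2,10-dibromo-11,11-dimethyl-3-methylidenespiro[5.5]undec-9-en-7-one | O=C1CC=C(Br)C(C)(C)[C@]12CCC(=C)[C@@H](Br)C2
F4 | step 14 | (2S,3S,6S,8S)-2,10-dibromo-3-chloro-3,11,11-trimethyl-7-methylidenespiro[5.5]undec-9-en-8-ol | C=C1[C@@H](O)C=C(Br)C(C)(C)[C@]12CC[C@](C)(Cl)[C@@H](Br)C2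
F5 | step 14 | (2S,3S,6S,8R)-2,10-dibromo-3-chloro-3,11,11-trimethyl-7-methylidenespiro[5.5]undec-9-en-8-yl 4-nitrobenzoate | C=C1[C@H](OC(=O)c3ccc(cc3)[N+](=O)[O-])C=C(Br)C(C)(C)[C@]12CC[C@](C)(Cl)[C@@H](Br)C2
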